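Ring A, the nine-membered carbocycle, contains the run C7(O)–C8=C9–C10–C11(=C19H2). Read backwards, this is a cyclohexanone (C7) whose α-carbon C11 has been moved three atoms away, with the C19 methylene marking the broken C7–C11 bond. The route therefore builds a trans-3,4-disubstituted cyclohexanone carrying, on quaternary C11, a (Z)-3-iodoallyl chain and a CH2SPh group, and expands it in one radical chain: the C8 vinyl radical adds to the C7 carbonyl, the alkoxy radical cleaves C7–C11, and C19 loses PhS•, giving the ring, the cis-enone and the exocyclic methylene together. Methyl addition, lactonisation, directed epoxidation and an aldol condensation with a side-chain aldehyde finish the target.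

Key step: step 10

Atom labels (target numbering): C1 (OCH2), O2, C3 (lactone C=O), C4, C4a, C5, C6, C7 (C(CH3)OH), C8, C9, C10, C11 (=C19H2), C11a, C12 (=CH), C13 (CHOAc), C14, C15 (CMe2); ring A is the nine-membered carbocycle, ring B the lactone.

Remark: C11 of the ring-expansion substrate becomes trigonal in step 10, so its configuration is a design choice. The route makes the epimer with the iodoallyl chain cis to the C11a substituent, because that chain is then axial in the chair that keeps the C4a and C11a groups equatorial and lies over the C7 carbonyl face. The quaternary carbon is completed by phenylthiomethylation after the iodoallyl group is in place, so that no enolate with a β-phenylthio leaving group is needed.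

Remark: in step 14 the antipode of the ProPhenol ligand is chosen that gives the R carbinol.

Step 1
Reactants: 1 ethyl propiolate
Product: 2 ethyl (Z)-3-iodoprop-2-enoate
Conditions: NaI, AcOH, 70 °C
Reagents that add atoms: sodium iodide, [Na+].[I-]
Why: Conjugate hydroiodination of the ynoate (iodide adds to the β-carbon and the allenolate is protonated anti) should give the Z iodoacrylate under kinetic control.

Step 2
Reactants: 2 ethyl (Z)-3-iodoprop-2-enoate
Product: 3 (Z)-3-iodoprop-2-en-1-ol
Conditions: i-Bu2AlH (2.2 equiv), CH2Cl2, −78 °C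
Reagents that add atoms: none
Why: Hydride reduction of the ester by i-Bu2AlH at low temperature should give the allylic alcohol without touching the vinyl iodide or its Z geometry.

Step 3
Reactants: 3 (Z)-3-iodoprop-2-en-1-ol
Product: 4 (Z)-3-bromo-1-iodoprop-1-ene
Conditions: CBr4, PPh3, CH2Cl2, 0 °C
Reagents that add atoms: carbon tetrabromide, BrC(Br)(Br)Br
Why: The Appel reaction turns the primary allylic alcohol into the bromide by SN2 displacement of an oxyphosphonium group under neutral conditions, so the (Z)-vinyl iodide is kept.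

Step 4
Reactants: 5 methyl 4-oxobutanoate; 6 but-3-en-2-one
Product: 8 methyl 2-[(1R)-4-oxocyclohex-2-en-1-yl]acetate, via keto aldehyde 7 (not isolated)
Conditions: (R)-α,α-diphenylprolinol trimethylsilyl ether (10 mol %), ethyl 3,4-dihydroxybenzoate (20 mol %), neat, 4 °C; then TsOH·H2O (cat.), PhMe, 60 °C
Reagents that add atoms: none
Why: In this enamine-catalysed asymmetric Michael addition the diphenyl(silyloxy)methyl group of the R catalyst shields one face of the E enamine of 5, so that butenone adds to the other face and sets C4a as R, and the acid-catalysed intramolecular aldol condensation of 7 then closes the cyclohexenone.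

Step 5
Reactants: 8 methyl 2-[(1R)-4-oxocyclohex-2-en-1-yl]acetate; 4 (Z)-3-bromo-1-iodoprop-1-ene
Product: 10 methyl 2-[(1R,2R,3S)-3-[(Z)-3-iodoprop-2-en-1-yl]-2-{[dimethyl(propan-2-yloxy)silyl]methyl}-4-oxocyclohexyl]acetate, via magnesium enolate 9 (not isolated)
Conditions: i-PrOMe2SiCH2MgCl (1.3 equiv; from i-PrOMe2SiCH2Cl and Mg), CuBr·SMe2 (10 mol %), THF, −78 °C; then 4 (2 equiv), HMPA, −78 → 0 °C
Reagents that add atoms: [dimethyl(propan-2-yloxy)silyl]methylmagnesium chloride, CC(C)O[Si](C)(C)C[Mg]Cl
Why: Copper-catalysed conjugate addition of the silylmethyl Grignard reagent (a hydroxymethyl anion equivalent) occurs anti to the C4a side chain and sets C11a trans, and the regiodefined magnesium enolate 9 is then C-alkylated by the allylic bromide anti to the new C11a group (conjugate addition–enolate alkylation), the C11 centre being temporary.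

Step 6
Reactants: 10 methyl 2-[(1R,2R,3S)-3-[(Z)-3-iodoprop-2-en-1-yl]-2-{[dimethyl(propan-2-yloxy)silyl]methyl}-4-oxocyclohexyl]acetate
Product: 11 methyl 2-[(1R,2R,3S)-2-(hydroxymethyl)-3-[(Z)-3-iodoprop-2-en-1-yl]-4-oxocyclohexyl]acetate
Conditions: KF, KHCO3, 30% H2O2, THF/MeOH, rt
Reagents that add atoms: hydrogen peroxide, OO
Why: Tamao oxidation replaces the C–Si bond of the alkoxysilane by C–OH under buffered peroxide–fluoride conditions that the ketone, the ester and the vinyl iodide should tolerate, and it is placed before any sulfide is present.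

Step 7
Reactants: 11 methyl 2-[(1R,2R,3S)-2-(hydroxymethyl)-3-[(Z)-3-iodoprop-2-en-1-yl]-4-oxocyclohexyl]acetate
Product: 12 methyl 2-[(1R,2R,3S)-2-{[tert-butyl(dimethyl)silyl]oxymethyl}-3-[(Z)-3-iodoprop-2-en-1-yl]-4-oxocyclohexyl]acetate
Conditions: TBSCl, imidazole, DMF, 0 °C → rt
Reagents that add atoms: tert-butyldimethylsilyl chloride, CC(C)(C)[Si](C)(C)Cl
Why: Silylation of the primary alcohol, carried out on the crude alcohol so that it cannot lactonise onto the ester, gives a silyl ether that should survive every step up to the lactonisation.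

Step 8
Reactants: 12 methyl 2-[(1R,2R,3S)-2-{[tert-butyl(dimethyl)silyl]oxymethyl}-3-[(Z)-3-iodoprop-2-en-1-yl]-4-oxocyclohexyl]acetate
Product: 13 methyl 2-[(1R,2R)-2-{[tert-butyl(dimethyl)silyl]oxymethyl}-3-[(Z)-3-iodoprop-2-en-1-yl]-4-(trimethylsilyloxy)cyclohex-3-en-1-yl]acetate
Conditions: TMSCl, NaI, Et3N, MeCN, rt
Reagents that add atoms: chlorotrimethylsilane, C[Si](C)(C)Cl
Why: Enol silylation under equilibrating conditions with iodotrimethylsilane made in the flask (thermodynamic enol silylation) should favour the more substituted C7=C11 enol ether, which removes the temporary C11 centre and fixes the site of the next C–C bond.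

Step 9
Reactants: 13 methyl 2-[(1R,2R)-2-{[tert-butyl(dimethyl)silyl]oxymethyl}-3-[(Z)-3-iodoprop-2-en-1-yl]-4-(trimethylsilyloxy)cyclohex-3-en-1-yl]acetate
Product: 14 methyl 2-[(1R,2R,3S)-2-{[tert-butyl(dimethyl)silyl]oxymethyl}-3-[(Z)-3-iodoprop-2-en-1-yl]-4-oxo-3-[(phenylsulfanyl)methyl]cyclohexyl]acetate
Conditions: PhSCH2Cl (1.2 equiv), ZnBr2 (10 mol %), CH2Cl2, 0 °C → rt
Reagents that add atoms: chloromethyl phenyl sulfide, ClCSc1ccccc1
Why: Lewis-acid-promoted α-phenylthiomethylation of the silyl enol ether (SN1-type alkylation by the PhS=CH2+ ion) builds the quaternary C11 without an enolate that could expel thiolate, and the electrophile is expected to enter anti to the neighbouring C11a substituent, which leaves the iodoallyl chain cis to it.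

Step 10
Reactants: 14 methyl 2-[(1R,2R,3S)-2-{[tert-butyl(dimethyl)silyl]oxymethyl}-3-[(Z)-3-iodoprop-2-en-1-yl]-4-oxo-3-[(phenylsulfanyl)methyl]cyclohexyl]acetate
Product: 15 methyl 2-[(1R,2R,5Z)-2-{[tert-butyl(dimethyl)silyl]oxymethyl}-3-methylidene-7-oxocyclonon-5-en-1-yl]acetate
Conditions: Bu3SnSnBu3 (1.5 equiv), hν (sunlamp, Pyrex), PhH (0.005 M), 80 °C
Reagents that add atoms: none
Why: Proposed new method: Bu3Sn• from photolysis of the ditin removes iodine from C8, the σ-vinyl radical adds 5-exo-trig to the C7 carbonyl carbon to give a cis-fused bicyclo[4.3.0]nonenyloxy radical, β-scission of C7–C11 opens this to ring A with a tertiary radical on C11, and that radical expels PhS• from C19, which attacks the ditin and so returns Bu3Sn• to the chain. The closest known reactions are the Dowd–Beckwith three-carbon ring expansion (radical addition to a ketone, then β-scission of the alkoxy radical) and the allyl sulfide–ditin chain of the Keck radical allylation (β-loss of PhS• and its capture by ditin); their combination with a vinyl radical as the attacking species has not been described, and since the net change is loss of I and SPh and not a reduction, no tin hydride is used, which removes hydrogen transfer to the vinyl radical as the main competitor. The one ring that is closed, the nine-membered ring A, is formed by ring expansion (the six-membered ring plus the C8–C10 bridge by way of a transient five-membered ring) and not by end-to-end cyclisation. No stereocentre is created: C11 becomes trigonal, C4a and C11a are not involved, and the Z geometry of C8=C9 is imposed by the five-membered ring in which the alkene sits when C7–C8 forms. The selectivity needed is cleavage of C7–C11 and not of C7–C6 or C7–C8, and it is secured by the tertiary C11 radical, the conjugated enone that this cleavage creates, the high energy of the vinyl radical that reversal would give back, and the fast loss of PhS•. The axial iodoallyl chain on C11 holds C8 over the carbonyl face, and high dilution limits intermolecular diversion of the vinyl radical.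

Step 11
Reactants: 15 methyl 2-[(1R,2R,5Z)-2-{[tert-butyl(dimethyl)silyl]oxymethyl}-3-methylidene-7-oxocyclonon-5-en-1-yl]acetate
Product: 16 methyl 2-[(1R,2R,5Z,7S)-2-{[tert-butyl(dimethyl)silyl]oxymethyl}-7-hydroxy-7-methyl-3-methylidenecyclonon-5-en-1-yl]acetate
Conditions: MeLi, CeCl3, THF, −78 °C
Reagents that add atoms: methyllithium, [Li]C
Why: The organocerium reagent should add 1,2 to the enone carbonyl without enolising toward C10 or attacking the ester, and the methyl group is expected to enter from the open peripheral face of the C7 carbonyl of the cis-cyclononenone so that the C7 hydroxyl lies on the same side of ring A as the C11a substituent (substrate control).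

Step 12
Reactants: 16 methyl 2-[(1R,2R,5Z,7S)-2-{[tert-butyl(dimethyl)silyl]oxymethyl}-7-hydroxy-7-methyl-3-methylidenecyclonon-5-en-1-yl]acetate
Product: 17 ring A/ring B lactone (trans-fused; C7 S tertiary alcohol; Z C8=C9; C11 methylene)
Conditions: TBAF, THF, 0 °C → rt
Reagents that add atoms: none
Why: Fluoride cleaves the primary silyl ether and the freed alkoxide closes the six-membered lactone onto the C3 methyl ester (desilylation–transesterification, 6-exo-trig), the trans ring fusion being fixed by C4a and C11a.

Step 13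
Reactants: 17 ring A/ring B lactone (trans-fused; C7 S tertiary alcohol; Z C8=C9; C11 methylene)
Product: 18 epoxy lactone (C8/C9 epoxide on the face of the C7 hydroxyl; C11 methylene kept)
Conditions: VO(acac)2 (5 mol %), t-BuOOH, CH2Cl2, 0 °C → rt
Reagents that add atoms: tert-butyl hydroperoxide, CC(C)(C)OO
Why: Hydroxyl-directed vanadium-catalysed epoxidation delivers oxygen to C8=C9 from the face of the C7 hydroxyl, which gives the cis epoxy alcohol typical of medium-ring allylic alcohols and leaves the undirected C11 methylene alone, so C8 and C9 are set by C7.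

Step 14
Reactants: 19 3-methylbut-2-enal; 1 ethyl propiolate
Product: 20 ethyl (4R)-4-hydroxy-6-methylhept-5-en-2-ynoate
Conditions: Me2Zn (3 equiv), ProPhenol ligand (10 mol %; antipode giving the R alcohol), Ph3P=O (20 mol %), PhMe, 0 °C
Reagents that add atoms: none
Why: Addition of the zinc alkynylide to the enal inside a dinuclear zinc–ProPhenol complex (catalytic asymmetric alkynylation) sets the C13 carbinol centre, the ligand antipode being chosen for the R alcohol.

Step 15
Reactants: 20 ethyl (4R)-4-hydroxy-6-methylhept-5-en-2-ynoate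
Product: 21 ethyl (4S)-4-[(2R)-3,3-dimethyloxiran-2-yl]-4-hydroxybut-2-ynoate
Conditions: mCPBA, NaHCO3, CH2Cl2, 0 °C
Reagents that add atoms: 3-chloroperoxybenzoic acid, OOC(=O)c1cccc(Cl)c1
Why: Hydroxyl-directed peracid epoxidation takes place on the conformer that minimises allylic 1,3-strain between the C13 substituents and the cis methyl group of the trisubstituted alkene, which should give the threo epoxy alcohol and so sets C14 from C13, while the electron-poor alkyne is inert.

Step 16
Reactants: 21 ethyl (4S)-4-[(2R)-3,3-dimethyloxiran-2-yl]-4-hydroxybut-2-ynoate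
Product: 22 ethyl (4S)-4-[(2R)-3,3-dimethyloxiran-2-yl]-4-(triethylsilyloxy)but-2-ynoate
Conditions: TESCl, imidazole, CH2Cl2, 0 °C
Reagents that add atoms: chlorotriethylsilane, CC[Si](CC)(CC)Cl
Why: Silylation of the secondary alcohol under imidazole buffering protects the C13 oxygen for the aldol step without opening the epoxide.

Step 17
Reactants: 22 ethyl (4S)-4-[(2R)-3,3-dimethyloxiran-2-yl]-4-(triethylsilyloxy)but-2-ynoate
Product: 23 ethyl (2Z,4S)-4-[(2R)-3,3-dimethyloxiran-2-yl]-4-(triethylsilyloxy)but-2-enoate
Conditions: H2 (1 atm), Pd on CaCO3 poisoned with Pb(OAc)2 (Lindlar catalyst), quinoline, EtOAc, rt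
Reagents that add atoms: none
Why: Lindlar semihydrogenation reduces the alkyne to the cis enoate and stops there, which turns C12 into an alkene carbon that ozone can cleave.

Step 18
Reactants: 23 ethyl (2Z,4S)-4-[(2R)-3,3-dimethyloxiran-2-yl]-4-(triethylsilyloxy)but-2-enoate
Product: 24 (2R)-2-[(2R)-3,3-dimethyloxiran-2-yl]-2-(triethylsilyloxy)acetaldehyde
Conditions: O3, CH2Cl2, −78 °C; then PPh3, −78 °C → rt
Reagents that add atoms: ozone, [O-][O+]=O
Why: Ozonolysis with reductive work-up cleaves the enoate C=C to the C12 aldehyde under neutral conditions that should neither epimerise C13 nor open the epoxide.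

Step 19
Reactants: 18 epoxy lactone (C8/C9 epoxide on the face of the C7 hydroxyl; C11 methylene kept); 24 (2R)-2-[(2R)-3,3-dimethyloxiran-2-yl]-2-(triethylsilyloxy)acetaldehyde
Product: 26 aldol adduct (C4–C12 bond; C12 hydroxyl; mixture at C4 and C12), via dilithium alkoxide enolate 25 (not isolated)
Conditions: LiN(i-Pr)2 (2.2 equiv), THF, −78 °C; then 24, −78 °C; AcOH quench
Reagents that add atoms: none
Why: Lithium enolate aldol addition, in which one equivalent of amide covers the C7 hydroxyl and the syn C7 alkoxide cannot reach the rear of the C8–O bond, joins C4 to C12 at −78 °C faster than the aldehyde can enolise, and the two new centres are left uncontrolled because step 20 removes both.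

Step 20
Reactants: 26 aldol adduct (C4–C12 bond; C12 hydroxyl; mixture at C4 and C12)
Product: 28 (E)-alkylidene lactone (C4=C12; C13 triethylsilyl ether), via aldol acetate 27 (not isolated)
Conditions: Ac2O, Et3N, DMAP (cat.), CH2Cl2, 0 °C; then DBU, rt
Reagents that add atoms: none
Why: Acetylation of the secondary aldol hydroxyl (the hindered tertiary C7 hydroxyl should not react) followed by E1cB elimination through the lactone enolate gives the conjugated alkylidene lactone, the E isomer with the vinyl hydrogen on the carbonyl side being expected as the more stable product.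

Step 21
Reactants: 28 (E)-alkylidene lactone (C4=C12; C13 triethylsilyl ether)
Product: 29 C13 alcohol (deacetyl target)
Conditions: TBAF, AcOH (1:1), THF, 0 °C
Reagents that add atoms: none
Why: Acetic-acid-buffered fluoride desilylation frees the C13 hydroxyl without a free alkoxide that could start a Payne rearrangement, and the E geometry keeps that hydroxyl away from the lactone carbonyl.

Step 22
Reactants: 29 C13 alcohol (deacetyl target)
Product: 30 CNP0113449.2 (target)
Conditions: Ac2O, pyridine, DMAP (cat.), CH2Cl2, 0 °C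
Reagents that add atoms: acetic anhydride, CC(=O)OC(C)=O
Why: DMAP-catalysed acetylation is selective for the secondary allylic C13 hydroxyl over the hindered tertiary C7 hydroxyl and completes the target.

Compound list

1 | ethyl propiolate | CCOC(=O)C#C | starting material
2 | ethyl (Z)-3-iodoprop-2-enoate | CCOC(=O)/C=C\I | intermediate
3 | (Z)-3-iodoprop-2-en-1-ol | OC/C=C\I | intermediate
4 | (Z)-3-bromo-1-iodoprop-1-ene | BrC/C=C\I | intermediate
5 | methyl 4-oxobutanoate | COC(=O)CCC=O | starting material
6 | but-3-en-2-one | CC(=O)C=C | starting material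
7 | methyl (3R)-3-formyl-6-oxoheptanoate (keto aldehyde, formed in the flask) | CC(=O)CC[C@H](CC(=O)OC)C=O | intermediate
8 | methyl 2-[(1R)-4-oxocyclohex-2-en-1-yl]acetate | O=C1CC[C@H](CC(=O)OC)C=C1 | intermediate
9 | chloromagnesium enolate of the trans conjugate adduct (C7–OMgCl, C7=C11; formed in the flask) | Cl[Mg]OC1=C[C@H](C[Si](C)(C)OC(C)C)[C@@H](CC(=O)OC)CC1 | intermediate
10 | methyl 2-[(1R,2R,3S)-3-[(Z)-3-iodoprop-2-en-1-yl]-2-{[dimethyl(propan-2-yloxy)silyl]methyl}-4-oxocyclohexyl]acetate (all-trans) | I/C=C\C[C@@H]1C(=O)CC[C@H](CC(=O)OC)[C@H]1C[Si](C)(C)OC(C)C | intermediate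
11 | methyl 2-[(1R,2R,3S)-2-(hydroxymethyl)-3-[(Z)-3-iodoprop-2-en-1-yl]-4-oxocyclohexyl]acetate | I/C=C\C[C@@H]1C(=O)CC[C@H](CC(=O)OC)[C@H]1CO | intermediate
12 | methyl 2-[(1R,2R,3S)-2-{[tert-butyl(dimethyl)silyl]oxymethyl}-3-[(Z)-3-iodoprop-2-en-1-yl]-4-oxocyclohexyl]acetate | I/C=C\C[C@@H]1C(=O)CC[C@H](CC(=O)OC)[C@H]1CO[Si](C)(C)C(C)(C)C | intermediate
13 | methyl 2-[(1R,2R)-2-{[tert-butyl(dimethyl)silyl]oxymethyl}-3-[(Z)-3-iodoprop-2-en-1-yl]-4-(trimethylsilyloxy)cyclohex-3-en-1-yl]acetate | I/C=C\CC1=C(O[Si](C)(C)C)CC[C@H](CC(=O)OC)[C@H]1CO[Si](C)(C)C(C)(C)C | intermediate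
14 | methyl 2-[(1R,2R,3S)-2-{[tert-butyl(dimethyl)silyl]oxymethyl}-3-[(Z)-3-iodoprop-2-en-1-yl]-4-oxo-3-[(phenylsulfanyl)methyl]cyclohexyl]acetate (ring-expansion substrate; iodoallyl cis to the C11a group) | I/C=C\C[C@@]1(CSc2ccccc2)C(=O)CC[C@H](CC(=O)OC)[C@H]1CO[Si](C)(C)C(C)(C)C | intermediate
15 | methyl 2-[(1R,2R,5Z)-2-{[tert-butyl(dimethyl)silyl]oxymethyl}-3-methylidene-7-oxocyclonon-5-en-1-yl]acetate (cyclononadienone) | C=C1C/C=C\C(=O)CC[C@H](CC(=O)OC)[C@H]1CO[Si](C)(C)C(C)(C)C | intermediate
16 | methyl 2-[(1R,2R,5Z,7S)-2-{[tert-butyl(dimethyl)silyl]oxymethyl}-7-hydroxy-7-methyl-3-methylidenecyclonon-5-en-1-yl]acetate | C=C1C/C=C\[C@@](C)(O)CC[C@H](CC(=O)OC)[C@H]1CO[Si](C)(C)C(C)(C)C | intermediate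
17 | ring A/ring B lactone: trans-fused, C7 S tertiary alcohol, Z C8=C9, C11 methylene | C=C1C/C=C\[C@@](C)(O)CC[C@@H]2CC(=O)OC[C@@H]12 | intermediate
18 | epoxy lactone: as 17 with the C8/C9 epoxide on the face of the C7 hydroxyl | C=C1C[C@H]2O[C@H]2[C@@](C)(O)CC[C@@H]2CC(=O)OC[C@@H]12 | intermediate
19 | 3-methylbut-2-enal | CC(C)=CC=O | starting material
20 | ethyl (4R)-4-hydroxy-6-methylhept-5-en-2-ynoate | CCOC(=O)C#C[C@H](O)C=C(C)C | intermediate
21 | ethyl (4S)-4-[(2R)-3,3-dimethyloxiran-2-yl]-4-hydroxybut-2-ynoate | CCOC(=O)C#C[C@H](O)[C@H]1OC1(C)C | intermediate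
22 | ethyl (4S)-4-[(2R)-3,3-dimethyloxiran-2-yl]-4-(triethylsilyloxy)but-2-ynoate | CCOC(=O)C#C[C@H](O[Si](CC)(CC)CC)[C@H]1OC1(C)C | intermediate
23 | ethyl (2Z,4S)-4-[(2R)-3,3-dimethyloxiran-2-yl]-4-(triethylsilyloxy)but-2-enoate | CCOC(=O)/C=C\[C@H](O[Si](CC)(CC)CC)[C@H]1OC1(C)C | intermediate
24 | (2R)-2-[(2R)-3,3-dimethyloxiran-2-yl]-2-(triethylsilyloxy)acetaldehyde | O=C[C@H](O[Si](CC)(CC)CC)[C@H]1OC1(C)C | intermediate
25 | dilithium C7 alkoxide/C3–C4 enolate of 18 (formed in the flask) | C=C1C[C@H]2O[C@H]2[C@@](C)(O[Li])CC[C@@H]2C=C(O[Li])OC[C@@H]12 | intermediate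
26 | aldol adduct: 18 joined at C4 to C12 of 24, C12 hydroxyl, C13 triethylsilyl ether, mixture at C4 and C12 | C=C1C[C@H]2O[C@H]2[C@@](C)(O)CC[C@@H]2C(C(O)[C@H](O[Si](CC)(CC)CC)[C@H]3OC3(C)C)C(=O)OC[C@@H]12 | intermediate
27 | C12 acetate of 26 (formed in the flask) | C=C1C[C@H]2O[C@H]2[C@@](C)(O)CC[C@@H]2C(C(OC(C)=O)[C@H](O[Si](CC)(CC)CC)[C@H]3OC3(C)C)C(=O)OC[C@@H]12 | intermediate
28 | (E)-alkylidene lactone: C4=C12, (13S) triethylsilyl ether, (14R) epoxide | C=C1C[C@H]2O[C@H]2[C@@](C)(O)CC[C@@H]2/C(=C\[C@H](O[Si](CC)(CC)CC)[C@H]3OC3(C)C)C(=O)OC[C@@H]12 | intermediate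
29 | C13 alcohol (deacetyl target) | C=C1C[C@H]2O[C@H]2[C@@](C)(O)CC[C@@H]2/C(=C\[C@H](O)[C@H]3OC3(C)C)C(=O)OC[C@@H]12 | intermediate
30 | CNP0113449.2: trans-fused ring A/ring B lactone, (7S) C(CH3)OH, C8/C9 epoxide syn to the C7 hydroxyl, C11 methylene, (E)-C4=C12, (13S) acetate, (14R) epoxide | C=C1C[C@H]2O[C@H]2[C@@](C)(O)CC[C@@H]2/C(=C\[C@H](OC(C)=O)[C@H]3OC3(C)C)C(=O)OC[C@@H]12 | target

Total step count: 22. Longest linear sequence: 16 steps (steps 1–3, 5–13 and 19–22, from ethyl propiolate); the main line from methyl 4-oxobutanoate is 14 steps.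

Steps most likely to fail

1. Step 10 (the step labelled as a proposed new method). The C8 vinyl radical may be diverted before it reaches C7, by 1,5-hydrogen transfer from C19 or C11a or by addition to the solvent, or the chain may stall if the thiyl radical is not returned to tin. The fallback is the two-electron version of the same disconnection and uses known reactions only; it sets out from 13 and returns at 15. Mukaiyama aldol hydroxymethylation of the silyl enol ether with aqueous formaldehyde and Yb(OTf)3 (cat.) in THF/H2O should give the β-hydroxy ketone F1, and MsCl/Et3N the mesylate F2. Iodine–lithium exchange with t-BuLi (2 equiv, THF/pentane, −100 °C) is followed by addition of the vinyllithium to the C7 ketone, which gives the cis-fused bicyclic lithium alkoxide F3. On warming, F3 should undergo Grob (Wharton) fragmentation: the C7–C11 bond breaks, mesylate leaves C19 (anti alignment is available by rotation about C11–C19), and the C7 ketone, the Z C8=C9 bond and the C11 methylene of 15 appear together.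

2. Step 11. The methyl group may attack the wrong face of the C7 carbonyl, or attack with poor facial selectivity, and the error would be copied to C8 and C9 in step 13. The fallback sets out from 15 and returns at 18. Weitz–Scheffer epoxidation of the cis-enone (t-BuOOH, DBU, THF, 0 °C) should give the cis-epoxy ketone F4. MeMgBr in CH2Cl2/THF at −78 °C, with magnesium bridging the carbonyl and epoxide oxygens, should then add anti to C9 and give the syn epoxy alcohol F5. C7 is thereby fixed by C8 through chelation, and the facial choice moves to a different event, the conjugate attack of the hydroperoxide on C9. TBAF as in step 12 then closes the lactone to 18.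

3. Step 19. The α-silyloxy aldehyde may enolise with opening of its epoxide, the aldolate may revert on work-up, or the dianion may convert poorly. The fallback replaces aldol addition and elimination by an olefination; it sets out from 18 and returns at 29. N-(Trimethylsilyl)imidazole should give the C7 trimethylsilyl ether F6. LiN(i-Pr)2 and ClP(O)(OEt)2 (enol phosphate, then 1,3-shift of phosphorus from oxygen to carbon with excess amide) should give the α-phosphono lactone F7. Horner–Wadsworth–Emmons olefination with 24 (LiCl, DBU, MeCN) should give the bis-silylated (E)-alkylidene lactone F8, and TBAF/AcOH removes both silyl groups to give 29.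

Further compounds

F1 | step 10 | β-hydroxy ketone: 12 with an added CH2OH on C11 (trans to the C11a group) | I/C=C\C[C@@]1(CO)C(=O)CC[C@H](CC(=O)OC)[C@H]1CO[Si](C)(C)C(C)(C)C
F2 | step 10 | methanesulfonate of F1 | I/C=C\C[C@@]1(COS(C)(=O)=O)C(=O)CC[C@H](CC(=O)OC)[C@H]1CO[Si](C)(C)C(C)(C)C
F3 | step 10 | cis-fused bicyclic lithium alkoxide (C7–C8 bond formed, C19 mesylate) | [Li]O[C@@]12C=CC[C@]1(COS(C)(=O)=O)[C@H](CO[Si](C)(C)C(C)(C)C)[C@@H](CC(=O)OC)CC2
F4 | step 11 | cis-epoxy ketone (C8/C9 epoxide of 15) | C=C1C[C@H]2O[C@H]2C(=O)CC[C@H](CC(=O)OC)[C@H]1CO[Si](C)(C)C(C)(C)C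
F5 | step 11 | syn epoxy alcohol (C7 methyl carbinol of F4) | C=C1C[C@H]2O[C@H]2[C@@](C)(O)CC[C@H](CC(=O)OC)[C@H]1CO[Si](C)(C)C(C)(C)C
F6 | step 19 | C7 trimethylsilyl ether of 18 | C=C1C[C@H]2O[C@H]2[C@@](C)(O[Si](C)(C)C)CC[C@@H]2CC(=O)OC[C@@H]12
F7 | step 19 | C4 diethyl phosphonate of F6 | C=C1C[C@H]2O[C@H]2[C@@](C)(O[Si](C)(C)C)CC[C@@H]2C(P(=O)(OCC)OCC)C(=O)OC[C@@H]12
F8 | step 19 | (E)-alkylidene lactone with C7 trimethylsilyl and C13 triethylsilyl ethers | C=C1C[C@H]2O[C@H]2[C@@](C)(O[Si](C)(C)C)CC[C@@H]2/C(=C\[C@H](O[Si](CC)(CC)CC)[C@H]3OC3(C)C)C(=O)OC[C@@H]12
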